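**Retrosynthetic overview**
1. Target 14 ⇒ monomers 8 and 11 plus one CH2 unit. The Ar–CH2–Ar′ bridge is made last via a Mannich base and its o-quinone methide; each monomer has one free ring C–H, so the bridge position is fixed.
2. 8 and 11 ⇒ ketones 3 and 5. The aryl C–OMe bond ortho to the acyl group is the key bond, made by a formal C–H methoxylation (oxidative dearomatisation, oxa-Michael addition of MeOH, rearomatisation).
3. 3 and 5 ⇒ 4-methylresorcinol 1 plus acid chlorides 2 and 4 (Friedel–Crafts acylation).
4. No ring is built: both benzene rings come from 1.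

Assumption: the SMILES has no stereocentre, so the target is achiral and no stereocontrol is needed; intermediates 6, 7, 9 and 10 are racemic or diastereomeric mixtures that converge.
Ring numbering used in the Why lines for 3, 5 and their products: C1 acyl, C2 OH, C3 H, C4 OH, C5 CH3, C6 H.

**Step 1**
Reactants: 1 4-methylbenzene-1,3-diol (4-methylresorcinol); 2 3-methylbutanoyl chloride (isovaleryl chloride)
Product: 3 1-(2,4-dihydroxy-5-methylphenyl)-3-methylbutan-1-one
Conditions: AlCl3 (3 equiv), PhNO2, 0 → 60 °C; then ice/1 M HCl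
Reagents that add atoms: none
Why: Friedel–Crafts acylation (any O-acyl product undergoes Fries rearrangement under AlCl3) goes to the resorcinol carbon that is para to one OH and ortho to the other, because the carbon between the two OH groups is hindered.

**Step 2**
Reactants: 1 4-methylbenzene-1,3-diol; 4 2-methylpropanoyl chloride (isobutyryl chloride)
Product: 5 1-(2,4-dihydroxy-5-methylphenyl)-2-methylpropan-1-one
Conditions: AlCl3 (3 equiv), PhNO2, 0 → 60 °C; then ice/1 M HCl
Reagents that add atoms: none
Why: Same Friedel–Crafts acylation with the same regiochemical control as step 1.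

**Step 3**
Reactants: 3 1-(2,4-dihydroxy-5-methylphenyl)-3-methylbutan-1-one
Product: 8 1-(4,6-dihydroxy-2-methoxy-3-methylphenyl)-3-methylbutan-1-one, via quinol ether 6 (not isolated), via methanol adduct 7 (not isolated)
Conditions: PhI(OAc)2 (1.0 equiv), MeOH (0.03 M), −20 → 0 °C, 3 added slowly to the oxidant; then TsOH·H2O (20 mol%), 50 °C
Reagents that add atoms: methanol CO
Why: Proposed new method: a one-flask formal C–H methoxylation in which PhI(OAc)2 oxidises the resorcinol to a phenoxenium-type species with its charge on C1, C3 and C5, and MeOH is expected to trap it at the methyl-bearing C5 (as p-cresols give 4-methoxy-4-methyldienones) to give 6; in 6 the C6–H carbon is the β-carbon of a 2-acyl enone, so acid-catalysed oxa-Michael addition of MeOH gives 7, whose dienol ionises the tertiary, doubly allylic C5–OMe and loses H+ from C6, so that aromatisation fixes the new C6–O bond; the oxidant is used up before any electron-rich product exists; closest known reaction type: hypervalent-iodine dearomatisation of 4-alkylphenols to quinol ethers followed by Michael addition and loss of MeOH with C-, N- and S-nucleophiles (meta-functionalisation of phenols) and the quinol acetate 1,2-acyloxy shift, not shown with methanol as nucleophile or on acylresorcinols.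

**Step 4**
Reactants: 5 1-(2,4-dihydroxy-5-methylphenyl)-2-methylpropan-1-one
Product: 11 1-(4,6-dihydroxy-2-methoxy-3-methylphenyl)-2-methylpropan-1-one, via quinol ether 9 (not isolated), via methanol adduct 10 (not isolated)
Conditions: PhI(OAc)2 (1.0 equiv), MeOH (0.03 M), −20 → 0 °C, 5 added slowly to the oxidant; then TsOH·H2O (20 mol%), 50 °C
Reagents that add atoms: methanol CO
Why: Proposed new method: the same oxidative dearomatisation at C5, oxa-Michael addition of MeOH at C6 of the 2-acyl enone 9 and acid-promoted loss of the tertiary C5–OMe from 10 with rearomatisation as in step 3; closest known reaction type: quinol-ether formation from 4-alkylphenols with PhI(OAc)2/MeOH followed by Michael addition and rearomatisation with C-, N- and S-nucleophiles.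

**Step 5**
Reactants: 8 1-(4,6-dihydroxy-2-methoxy-3-methylphenyl)-3-methylbutan-1-one; 11 1-(4,6-dihydroxy-2-methoxy-3-methylphenyl)-2-methylpropan-1-one
Product: 14 1-[3-[[2,6-dihydroxy-4-methoxy-3-methyl-5-(2-methylpropanoyl)phenyl]methyl]-2,4-dihydroxy-6-methoxy-5-methylphenyl]-3-methylbutan-1-one, via Mannich base 12 (not isolated), via o-quinone methide 13 (not isolated)
Conditions: Me2NCH2NMe2 (1.05 equiv), 1,4-dioxane, 25 °C, then concentrate; then 11 (1.0 equiv), 1,4-dioxane, 100 °C
Reagents that add atoms: N,N,N',N'-tetramethylmethanediamine CN(C)CN(C)C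
Why: Phenolic Mannich reaction at the only free ring carbon of 8, then thermal loss of Me2NH gives o-quinone methide 13, which the only free ring carbon of 11 (flanked by two OH groups, strongly nucleophilic) captures in a conjugate Friedel–Crafts alkylation; no stereocentre is formed.

**Compound list**
1 | 4-methylbenzene-1,3-diol | Cc1ccc(O)cc1O | starting material
2 | 3-methylbutanoyl chloride | CC(C)CC(Cl)=O | starting material
3 | 1-(2,4-dihydroxy-5-methylphenyl)-3-methylbutan-1-one | CC(C)CC(=O)c1cc(C)c(O)cc1O | intermediate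
4 | 2-methylpropanoyl chloride | CC(C)C(Cl)=O | starting material
5 | 1-(2,4-dihydroxy-5-methylphenyl)-2-methylpropan-1-one | CC(C)C(=O)c1cc(C)c(O)cc1O | intermediate
6 | 5-hydroxy-4-methoxy-4-methyl-2-(3-methylbutanoyl)cyclohexa-2,5-dien-1-one (racemic) | CC(C)CC(=O)C1=CC(C)(OC)C(O)=CC1=O | intermediate (not isolated)
7 | 3-hydroxy-4,5-dimethoxy-4-methyl-6-(3-methylbutanoyl)cyclohex-2-en-1-one (diastereomer mixture) | CC(C)CC(=O)C1C(OC)C(C)(OC)C(O)=CC1=O | intermediate (not isolated)
8 | 1-(4,6-dihydroxy-2-methoxy-3-methylphenyl)-3-methylbutan-1-one | CC(C)CC(=O)c1c(OC)c(C)c(O)cc1O | intermediate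
9 | 5-hydroxy-4-methoxy-4-methyl-2-(2-methylpropanoyl)cyclohexa-2,5-dien-1-one (racemic) | CC(C)C(=O)C1=CC(C)(OC)C(O)=CC1=O | intermediate (not isolated)
10 | 3-hydroxy-4,5-dimethoxy-4-methyl-6-(2-methylpropanoyl)cyclohex-2-en-1-one (diastereomer mixture) | CC(C)C(=O)C1C(OC)C(C)(OC)C(O)=CC1=O | intermediate (not isolated)
11 | 1-(4,6-dihydroxy-2-methoxy-3-methylphenyl)-2-methylpropan-1-one | CC(C)C(=O)c1c(OC)c(C)c(O)cc1O | intermediate
12 | 1-{3-[(dimethylamino)methyl]-2,4-dihydroxy-6-methoxy-5-methylphenyl}-3-methylbutan-1-one | CC(C)CC(=O)c1c(OC)c(C)c(O)c(CN(C)C)c1O | intermediate (not isolated)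
13 | 3-hydroxy-5-methoxy-4-methyl-2-methylidene-6-(3-methylbutanoyl)cyclohexa-3,5-dien-1-one | CC(C)CC(=O)C1=C(OC)C(C)=C(O)C(=C)C1=O | intermediate (not isolated)
14 | 1-[3-[[2,6-dihydroxy-4-methoxy-3-methyl-5-(2-methylpropanoyl)phenyl]methyl]-2,4-dihydroxy-6-methoxy-5-methylphenyl]-3-methylbutan-1-one (achiral) | COc1c(C)c(O)c(Cc2c(O)c(C)c(OC)c(C(=O)C(C)C)c2O)c(O)c1C(=O)CC(C)C | target

**Total step count:** 5
**Longest linear sequence:** 3 (step 1, step 3, step 5; or step 2, step 4, step 5)

**Steps most likely to fail**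

Step 3 (proposed new method). Methanol may trap the oxidised ring at C3 instead of C5, the acid stage may give a methyl 1,2-shift (dienone–phenol rearrangement), or product 8 may add as a carbon nucleophile to dienone 6. The fallback is ketone-directed C–H hydroxylation, all known chemistry, setting out from 3 and coming back at 8. PivCl, Et3N and DMAP in CH2Cl2 give 4-methyl-6-(3-methylbutanoyl)-1,3-phenylene bis(2,2-dimethylpropanoate) F1. Pd(OAc)2 (10 mol%), K2S2O8, TFA/TFAA at 50 °C hydroxylate the only C–H ortho to the ketone and give, after aqueous work-up, 5-hydroxy-4-methyl-6-(3-methylbutanoyl)-1,3-phenylene bis(2,2-dimethylpropanoate) F2. MeI and K2CO3 in acetone at 50 °C give 5-methoxy-4-methyl-6-(3-methylbutanoyl)-1,3-phenylene bis(2,2-dimethylpropanoate) F3. NaOMe in MeOH at 25 °C removes both pivalates and returns 8.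

Step 4 (the same new method on the isobutyryl series, with the same failure modes). The fallback sets out from 5 and comes back at 11 by the same known sequence. Pivaloylation gives 4-methyl-6-(2-methylpropanoyl)-1,3-phenylene bis(2,2-dimethylpropanoate) F4. Pd-catalysed ketone-directed ortho-hydroxylation gives 5-hydroxy-4-methyl-6-(2-methylpropanoyl)-1,3-phenylene bis(2,2-dimethylpropanoate) F5. O-Methylation gives 5-methoxy-4-methyl-6-(2-methylpropanoyl)-1,3-phenylene bis(2,2-dimethylpropanoate) F6, and methanolysis returns 11.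

Step 5. The amine and heat can cause retro-Mannich methylene exchange, which would give the two symmetrical dimers, and 13 can oligomerise. The fallback avoids the amine and the free quinone methide, setting out from 8 and coming back at 14. Vilsmeier–Haack formylation (POCl3, DMF, EtOAc, 0 → 25 °C; then H2O, 60 °C) at the only free ring carbon gives 2,6-dihydroxy-4-methoxy-3-methyl-5-(3-methylbutanoyl)benzaldehyde F7. A reductive Friedel–Crafts benzylation of 11 with F7 (Et3SiH, TFA/CH2Cl2, 0 → 25 °C, ionic hydrogenation of the diarylcarbinol cation) then gives 14.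

**Further compounds**
F1 | step 3 | 4-methyl-6-(3-methylbutanoyl)-1,3-phenylene bis(2,2-dimethylpropanoate) | CC(C)CC(=O)c1cc(C)c(OC(=O)C(C)(C)C)cc1OC(=O)C(C)(C)C
F2 | step 3 | 5-hydroxy-4-methyl-6-(3-methylbutanoyl)-1,3-phenylene bis(2,2-dimethylpropanoate) | CC(C)CC(=O)c1c(O)c(C)c(OC(=O)C(C)(C)C)cc1OC(=O)C(C)(C)C
F3 | step 3 | 5-methoxy-4-methyl-6-(3-methylbutanoyl)-1,3-phenylene bis(2,2-dimethylpropanoate) | CC(C)CC(=O)c1c(OC)c(C)c(OC(=O)C(C)(C)C)cc1OC(=O)C(C)(C)C
F4 | step 4 | 4-methyl-6-(2-methylpropanoyl)-1,3-phenylene bis(2,2-dimethylpropanoate) | CC(C)C(=O)c1cc(C)c(OC(=O)C(C)(C)C)cc1OC(=O)C(C)(C)C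
F5 | step 4 | 5-hydroxy-4-methyl-6-(2-methylpropanoyl)-1,3-phenylene bis(2,2-dimethylpropanoate) | CC(C)C(=O)c1c(O)c(C)c(OC(=O)C(C)(C)C)cc1OC(=O)C(C)(C)C
F6 | step 4 | 5-methoxy-4-methyl-6-(2-methylpropanoyl)-1,3-phenylene bis(2,2-dimethylpropanoate) | CC(C)C(=O)c1c(OC)c(C)c(OC(=O)C(C)(C)C)cc1OC(=O)C(C)(C)C
F7 | step 5 | 2,6-dihydroxy-4-methoxy-3-methyl-5-(3-methylbutanoyl)benzaldehyde | CC(C)CC(=O)c1c(OC)c(C)c(O)c(C=O)c1O
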